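The rate constants were set for the occasion; the result is computed.

At constant temperature the clock is 10 d, and I reckon both flasks by counting how many half-lives of the electrophile fit into it.

all flasks: electrophile 0.40 M; protic impurity 8.00 mM; time 10 d

| flask | nucleophile |
|---|---|
| Sunday's | 2.00 equiv |
| Friday's | 4.00 equiv |

- part of the electrophile that has reacted at the end, Sunday's
- part of the electrophile that has reacted at the end, Friday's
- what raising the equivalents of nucleophile from its lowest to its highest value here does to the part of the electrophile that has reacted (changes below 5 percentage points count as none) (it rises / it falls / no change)

    electrophile + nucleophile → acid set free + target (k1 = 1.6 × 10⁻⁴ M⁻¹ min⁻¹)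
    electrophile + protic impurity → quenched substrate (k2 = 0.012 M⁻¹ min⁻¹)
    electrophile + target → side product (k3 = 2.7 × 10⁻⁴ M⁻¹ min⁻¹)
    nucleophile + acid set free ⇌ protonated nucleophile, settled at all times (K4 = 940 M⁻¹)
    nucleophile ⇌ dormant form (K5 = 2.7, k5 = 5.5 × 10⁻⁴ min⁻¹)

- a species is counted by the electrophile in it: one side product counts as two
- run time (Sunday's): 10 d

Does the protic impurity matter? Against the electrophile it has a half-life of 0.100 d, far shorter than the run, so it costs the electrophile its 2.00% of the charge early.

How much nucleophile is free? Its exchange with the dormant form relaxes with a half-life of 0.639 d. That is shorter than the half-life of the electrophile by step 1 at the charged nucleophile, 3.8 d in Sunday's and 1.88 d in Friday's. So I take the balance from the start, with 27.0% of the nucleophile free.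

What does that leave for the electrophile? I treat step 1 as pseudo-first-order in the electrophile, with the free nucleophile held at that share of its charge, which gives a working half-life of 13.9 d in Sunday's. Sunday's run holds 0.719 of them, and this count, run time over working half-life, is what I carry. Friday's, with twice the nucleophile, has 1.44.

Step 1 takes 0.5 raised to the count, subtracted from one: 39.2% in Sunday's and 63.1% in Friday's. With the impurity's share that makes 41.2% and 65.1%, so the part reacted rises by 24 percentage points.

Two things pull opposite ways and I leave both out. Acid set free takes nucleophile (750 is K4 times the charged nucleophile in Sunday's), and step 3 spends a second electrophile on target. By step 3 at the charged electrophile, target has a half-life of 4.5 d in Sunday's, shorter than the run.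

The forecast gives 52% and 76%, above my figures, and says it rises, holding that “free acid stays negligible”.

The flask gives 51.8% in Sunday's and 76.7% in Friday's, a change of 25 points, so the answer on the trend is: it rises.

Target plus half the side product measures step 1: 34.2% in Sunday's against my 39.2%, and 55.0% in Friday's against my 63.1%. The neighbour is Friday's with the electrophile at 0.16 M, the equivalents and the time held. Its count is 0.575, so step 1 should take 32.9%. The neighbour shows target 25.4% and side product 15.0%, which puts 32.9% through step 1, and 45.4% of its electrophile has reacted.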